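**Plan**

Atoms are numbered in the order of the target SMILES; the stereocentres are C8, C13, C15, C20, C26 and C27.
Retrosynthesis: first cut the lactone bond O10–C11, the cyclopentene (C23=C24 by metathesis, C25–C26 by allylation, C23–C27 by tethered alkenyl addition) and the piperidine bond N17–C16. Then contract the cyclopentanone across C14–C15 to a 1-alkenylcyclobutanol (C16–Br removed), and cut C15–C27, C15–C16, C7–C8 and C8–C20.
Forward ring order: pyrrolidinone template (opened again in step 10) → cyclobutanol → cyclopentanone → piperidine → cycloheptane → cyclopentene → lactone.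
Enabling feature: quaternary C15 lies in the cyclopentane between oxygenated C27 and the CH2 (C16) bound to N17, which is exactly what a bromonium-triggered semipinacol shift of a 1-alkenylcyclobutanol leaves behind.
Stereochemistry: C20 from a catalytic asymmetric malonate–nitroalkene Michael addition; C8 by alkylation trans to the C20 arm on the lactam; C15 and C13 in the ring expansion; C26 by kinetic protonation; C27 by the tether.

Key step: step 15

Assumption: the enantiomer of the nickel diamine catalyst in step 3 is the one that gives the S adduct, and (DHQD)2PHAL is taken as the cinchona ether matched to C8 in step 15 (otherwise its pseudoenantiomer (DHQ)2PHAL is used).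
Assumption: compounds 1, 3, 6, 10 and 18 are purchased.

**Route**

Step 1
Reactants: 1 5-(trimethylsilyl)pent-4-yn-1-ol
Product: 2 5-(trimethylsilyl)pent-4-ynal
Conditions: PhI(OAc)2, TEMPO (10 mol %), CH2Cl2, rt
Reagents that add atoms: none
Why: Oxoammonium (TEMPO) oxidation of a primary alcohol should stop at the aldehyde and leave the silyl alkyne untouched.

Step 2
Reactants: 2 5-(trimethylsilyl)pent-4-ynal; 3 nitromethane
Product: 5 (E)-trimethyl(6-nitrohex-5-en-1-yn-1-yl)silane, via nitro alcohol 4 (not isolated)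
Conditions: MeNO2, Et3N (cat.), THF, 0 °C to rt; then MsCl, Et3N, CH2Cl2, 0 °C
Reagents that add atoms: none
Why: Henry (nitroaldol) reaction followed by mesylation and E1cB elimination should give the conjugated nitroalkene in its more stable E geometry.

Step 3
Reactants: 5 (E)-trimethyl(6-nitrohex-5-en-1-yn-1-yl)silane; 6 dimethyl malonate
Product: 7 dimethyl 2-[(2S)-1-nitro-6-(trimethylsilyl)hex-5-yn-2-yl]propanedioate
Conditions: NiBr2(L)2 (2 mol %; L = N,N′-dibenzylcyclohexane-1,2-diamine, enantiomer giving (S)-7), toluene, rt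
Reagents that add atoms: none
Why: Catalytic asymmetric Michael addition of a malonate to a nitroalkene, in which the chiral nickel diamine complex holds the chelated malonate enolate and exposes one face of the nitroalkene, sets C20 as S.

Step 4
Reactants: 7 dimethyl 2-[(2S)-1-nitro-6-(trimethylsilyl)hex-5-yn-2-yl]propanedioate
Product: 9 methyl (3S,4S)-2-oxo-4-[4-(trimethylsilyl)but-3-yn-1-yl]pyrrolidine-3-carboxylate, via amino diester 8 (not isolated)
Conditions: Zn, AcOH, THF, rt; then Et3N, toluene, 80 °C
Reagents that add atoms: none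
Why: Dissolving-metal reduction of the nitro group gives the primary amine, which closes the lactam on one ester (5-exo-trig acyl substitution); C8 stays epimerisable and should settle trans to the C20 arm.

Step 5
Reactants: 9 methyl (3S,4S)-2-oxo-4-[4-(trimethylsilyl)but-3-yn-1-yl]pyrrolidine-3-carboxylate; 10 4-methylpent-1-en-3-one
Product: 11 methyl (3R,4S)-3-(4-methyl-3-oxopentyl)-2-oxo-4-[4-(trimethylsilyl)but-3-yn-1-yl]pyrrolidine-3-carboxylate
Conditions: DBU (10 mol %), MeCN, 0 °C to rt
Reagents that add atoms: none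
Why: Michael addition of the stabilised amido-ester enolate to the vinyl ketone builds quaternary C8, and the enone should approach the planar enolate anti to the butynyl arm on the neighbouring ring carbon, so the C7 chain ends trans to it.

Step 6
Reactants: 11 keto lactam ester
Product: 12 methyl (3R,4S)-2-oxo-3-{2-[2-(propan-2-yl)-1,3-dioxolan-2-yl]ethyl}-4-[4-(trimethylsilyl)but-3-yn-1-yl]pyrrolidine-3-carboxylate
Conditions: TMSOCH2CH2OTMS, TMSOTf (5 mol %), CH2Cl2, −78 to −20 °C
Reagents that add atoms: 1,2-bis(trimethylsilyloxy)ethane, C[Si](C)(C)OCCO[Si](C)(C)C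
Why: Silyl-triflate-catalysed ketalisation with the bis-silyl glycol ether, driven by Si–O–Si formation, should protect the only ketone (C4) while ester and lactam stay inert.

Step 7
Reactants: 12 ketal lactam ester
Product: 13 (3S,4S)-3-(hydroxymethyl)-3-{2-[2-(propan-2-yl)-1,3-dioxolan-2-yl]ethyl}-4-[4-(trimethylsilyl)but-3-yn-1-yl]pyrrolidin-2-one
Conditions: LiBH4, MeOH (1 equiv), THF, 0 to 40 °C
Reagents that add atoms: none
Why: Borohydride reduction with LiBH4 takes the ester to the C9 primary alcohol and does not reduce a secondary lactam.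

Step 8
Reactants: 13 hydroxymethyl lactam
Product: 14 TBDPS ether of 13
Conditions: TBDPSCl, imidazole, DMAP (cat.), DMF, 40 °C
Reagents that add atoms: tert-butyl(chloro)diphenylsilane, CC(C)(C)[Si](Cl)(c1ccccc1)c1ccccc1
Why: Silylation of the neopentyl primary alcohol; TBDPS is chosen because it should survive organolithiums, NBS and trifluoroacetic acid and it blocks retro-aldol loss of C9.

Step 9
Reactants: 14 TBDPS ether lactam
Product: 15 N-Boc lactam
Conditions: Boc2O, DMAP (cat.), Et3N, MeCN, rt
Reagents that add atoms: di-tert-butyl dicarbonate, CC(C)(C)OC(=O)OC(=O)OC(C)(C)C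
Why: DMAP-catalysed N-acylation turns the lactam into an imide-type carbonyl that is ready for nucleophilic ring opening.

Step 10
Reactants: 15 N-Boc lactam
Product: 16 tert-butyl N-[(2S,3S)-3-acetyl-3-({[tert-butyl(diphenyl)silyl]oxy}methyl)-5-[2-(propan-2-yl)-1,3-dioxolan-2-yl]-2-[4-(trimethylsilyl)but-3-yn-1-yl]pentyl]carbamate
Conditions: MeLi (1.2 equiv), THF, −78 °C; then H2O
Reagents that add atoms: methyllithium, [Li]C
Why: Nucleophilic acyl substitution in which MeLi adds to the activated ring carbonyl and the adduct opens to the carbamate anion, which should prevent a second addition and deliver the C15/C16 methyl ketone with N17 as NHBoc.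

Step 11
Reactants: 16 N-Boc amino methyl ketone
Product: 17 (E)-2,4,6-tri(propan-2-yl)benzenesulfonylhydrazone of 16
Conditions: 2,4,6-tri(propan-2-yl)benzenesulfonyl hydrazide, PPTS (cat.), THF, 40 °C
Reagents that add atoms: 2,4,6-tri(propan-2-yl)benzenesulfonyl hydrazide, NNS(=O)(=O)c1c(C(C)C)cc(C(C)C)cc1C(C)C
Why: Condensation to the arenesulfonylhydrazone needed for the Shapiro reaction, with the sulfonamide nitrogen syn to the methyl group, the only side that carries α-hydrogens.

Step 12
Reactants: 17 trisylhydrazone; 18 methyl 3-oxocyclobutane-1-carboxylate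
Product: 20 cis-hydroxy ester 1-alkenylcyclobutanol (NHBoc; silyl alkyne), via alkenyllithium 19 (not isolated)
Conditions: n-BuLi (3.2 equiv), THF, −78 to 0 °C; then 18, −78 °C; then H2O
Reagents that add atoms: none
Why: Shapiro reaction in which the trianion loses sulfinate and N2 to give the 2-lithioalkene at C15, which should add to the strained ketone faster than to the ester and anti to the ring ester, so that the hydroxyl ends cis to the ester.

Step 13
Reactants: 20 cyclobutanol with NHBoc
Product: 21 N-methyl carbamate cyclobutanol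
Conditions: NaH (1.05 equiv), MeI, THF/DMF, 0 °C
Reagents that add atoms: iodomethane, CI
Why: N-alkylation of the carbamate anion, the most acidic site, installs the N17 methyl group and removes the last N–H that could capture a bromonium ion.

Step 14
Reactants: 21 N-methyl carbamate cyclobutanol
Product: 22 1-alkenylcyclobutanol with terminal alkyne
Conditions: K2CO3 (cat.), MeOH, rt
Reagents that add atoms: none
Why: Base-catalysed methanolysis of the C(sp)–Si bond frees the terminal alkyne at a stage where no base-sensitive β-bromo ketone is yet present.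

Step 15
Reactants: 22 1-alkenylcyclobutanol with terminal alkyne
Product: 23 2-(bromomethyl)cyclopentanone with quaternary C15 (C13 and C15 as in the target)
Conditions: NBS (1.1 equiv), (DHQD)2PHAL (10 mol %), CH2Cl2, −40 °C
Reagents that add atoms: N-bromosuccinimide, O=C1CCC(=O)N1Br
Why: NBS, activated by the quinuclidine catalyst, transfers Br+ to the terminal carbon C16 of the 1,1-disubstituted olefin, and as positive charge builds at C15 the antiperiplanar cyclobutane bond C27–C14 shifts to C15 while the hydroxyl collapses to the C27 ketone, so C14–C15 and C16–Br form in one event. The closest known reaction is the halonium-induced semipinacol ring expansion of 1-alkenylcyclobutanols, which is also known in cinchona-catalysed asymmetric form. The cyclopentanone arises by ring enlargement through a 1,2-alkyl shift (four to five ring atoms), not by an exo or endo cyclisation. C15 is set by anti addition of bromine and C14 across the olefin, the face being chosen by the C8 stereocentre, which turns its three branches away from the four-membered ring, and reinforced by the chiral catalyst; C13 becomes stereogenic in the same event and, because hydroxyl and ester are cis in 22, should end cis to C8. The step needs migration of one of the two diastereotopic ring CH2 groups (one olefin face) and chemoselectivity over the alkyne and the carbamate; strain release lets the shift outrun other capture of the bromonium ion, the carbinol is the only O–H or N–H nucleophile, and C15 carries no hydrogen, so HBr cannot be lost.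

Step 16
Reactants: 23 2-(bromomethyl)cyclopentanone
Product: 24 α-(triethylsilyl)alkene (silicon on C23)
Conditions: Et3SiH, [Cp*Ru(MeCN)3]PF6 (3 mol %), CH2Cl2, 0 °C to rt
Reagents that add atoms: triethylsilane, CC[SiH](CC)CC
Why: Ruthenium-catalysed Markovnikov hydrosilylation of the terminal alkyne should place silicon on the internal carbon C23 and tolerate ketone, alkyl bromide, ester and carbamate.

Step 17
Reactants: 24 α-(triethylsilyl)alkene
Product: 25 2-iodoalkene (iodine on C23)
Conditions: NIS, 2,6-lutidine, (CF3)2CHOH, 0 °C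
Reagents that add atoms: N-iodosuccinimide, O=C1CCC(=O)N1I
Why: Iododesilylation (ipso substitution through the β-silyl cation) converts the 1,1-disubstituted vinylsilane into the 2-iodoalkene with the double bond kept in place.

Step 18
Reactants: 25 2-iodoalkene
Product: 27 spiro piperidine cyclopentanone, via amine trifluoroacetate 26 (not isolated)
Conditions: TFA, CH2Cl2 (anhydrous), 0 °C; then iPr2NEt, NaI (cat.), MeCN, 60 °C
Reagents that add atoms: none
Why: Acidolysis of the Boc group followed by intramolecular SN2 N-alkylation at C16 (6-exo-tet) closes the piperidine; any carbinolamine formed with the C27 ketone is reversible whereas alkylation is not, and quaternary C15 rules out elimination.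

Step 19
Reactants: 27 spiro piperidine cyclopentanone
Product: 29 trans-allyl ketone (allyl on C26 trans to the C13 ester), via lithium enolate 28 (not isolated)
Conditions: LiN(SiMe3)2 (1.05 equiv), THF, −78 °C; then allyl iodide, −78 to −40 °C
Reagents that add atoms: 3-iodoprop-1-ene, C=CCI
Why: Kinetic ketone enolate alkylation at C26, the only enolisable α-carbon because C15 is quaternary, with allyl iodide entering anti to the neighbouring C13 ester; the cold enolate should outpace N-allylation of the hindered amine.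

Step 20
Reactants: 29 trans-allyl ketone
Product: 31 cis-allyl ketone (C26 as in the target), via potassium enolate 30 (not isolated)
Conditions: KN(SiMe3)2 (1.1 equiv), THF, −78 °C; then AcOH, −78 °C
Reagents that add atoms: none
Why: Deprotonation to the tetrasubstituted enolate and kinetic protonation, in which the proton should reach C26 from the face opposite both the C13 ester and the C8 branch, which turns the allyl group onto the ester face (the contra-thermodynamic cis ketone, as in cis-2,3-disubstituted cyclopentanones made this way).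

Step 21
Reactants: 31 cis-allyl ketone
Product: 32 tricyclic tertiary allylic alcohol (seven-membered ring closed, C27 as in the target)
Conditions: CrCl2 (8 equiv), NiCl2 (2 mol %), DMSO, rt to 50 °C
Reagents that add atoms: none
Why: Intramolecular Nozaki–Hiyama–Kishi reaction in which the alkenylchromium species adds to the C27 ketone under non-basic conditions (7-exo-trig), so C26 should not epimerise, and the tether through C20 and C8 allows attack only from the face that C8 occupies, which sets C27 with its hydroxyl trans to C8.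

Step 22
Reactants: 32 tricyclic tertiary allylic alcohol
Product: 33 tetracyclic cyclopentene
Conditions: second-generation Grubbs catalyst (H2IMes)(PCy3)Cl2Ru=CHPh (5 mol %), camphorsulfonic acid (1.1 equiv), CH2Cl2, 40 °C
Reagents that add atoms: none
Why: Ring-closing olefin metathesis between the 1,1-disubstituted alkene at C23 and the allyl group forms the trisubstituted C23=C24 cyclopentene with loss of ethene, the amine being masked as its ammonium salt; only the cis arrangement set in steps 20 and 21 can close.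

Step 23
Reactants: 33 tetracyclic cyclopentene
Product: 35 pentacyclic lactone ketal, via hydroxy ester 34 (not isolated)
Conditions: TBAF, THF, rt to 40 °C; then DBU, toluene, 4 Å sieves, 80 °C
Reagents that add atoms: none
Why: Fluoride desilylation frees the C9 hydroxyl, and base-mediated transesterification (7-exo-trig acyl substitution) should close the lactone onto the C13 ester, which the cage holds on the same face.

Step 24
Reactants: 35 pentacyclic lactone ketal
Product: 36 CNP0242289.1 (target)
Conditions: 1 M HCl, THF, rt; NaHCO3 work-up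
Reagents that add atoms: water, O
Why: Acid-catalysed ketal hydrolysis unmasks the isopropyl ketone, and the lactone and the tertiary allylic alcohol (next to a protonated amine) should survive dilute aqueous acid.

**Compound list**

1 | 5-(trimethylsilyl)pent-4-yn-1-ol | C[Si](C)(C)C#CCCCO | starting material
2 | 5-(trimethylsilyl)pent-4-ynal | C[Si](C)(C)C#CCCC=O | intermediate
3 | nitromethane | C[N+](=O)[O-] | starting material
4 | 1-nitro-6-(trimethylsilyl)hex-5-yn-2-ol (racemic; not isolated) | C[Si](C)(C)C#CCCC(O)C[N+](=O)[O-] | intermediate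
5 | (E)-trimethyl(6-nitrohex-5-en-1-yn-1-yl)silane | C[Si](C)(C)C#CCC/C=C/[N+](=O)[O-] | intermediate
6 | dimethyl malonate | COC(=O)CC(=O)OC | starting material
7 | dimethyl 2-[(2S)-1-nitro-6-(trimethylsilyl)hex-5-yn-2-yl]propanedioate | COC(=O)C(C(=O)OC)[C@@H](C[N+](=O)[O-])CCC#C[Si](C)(C)C | intermediate
8 | dimethyl 2-[(2S)-1-amino-6-(trimethylsilyl)hex-5-yn-2-yl]propanedioate (not isolated) | COC(=O)C(C(=O)OC)[C@@H](CN)CCC#C[Si](C)(C)C | intermediate
9 | methyl (3S,4S)-2-oxo-4-[4-(trimethylsilyl)but-3-yn-1-yl]pyrrolidine-3-carboxylate (3,4-trans) | COC(=O)[C@@H]1C(=O)NC[C@H]1CCC#C[Si](C)(C)C | intermediate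
10 | 4-methylpent-1-en-3-one | C=CC(=O)C(C)C | starting material
11 | methyl (3R,4S)-3-(4-methyl-3-oxopentyl)-2-oxo-4-[4-(trimethylsilyl)but-3-yn-1-yl]pyrrolidine-3-carboxylate | COC(=O)[C@@]1(CCC(=O)C(C)C)C(=O)NC[C@H]1CCC#C[Si](C)(C)C | intermediate
12 | methyl (3R,4S)-2-oxo-3-{2-[2-(propan-2-yl)-1,3-dioxolan-2-yl]ethyl}-4-[4-(trimethylsilyl)but-3-yn-1-yl]pyrrolidine-3-carboxylate | COC(=O)[C@@]1(CCC2(OCCO2)C(C)C)C(=O)NC[C@H]1CCC#C[Si](C)(C)C | intermediate
13 | (3S,4S)-3-(hydroxymethyl)-3-{2-[2-(propan-2-yl)-1,3-dioxolan-2-yl]ethyl}-4-[4-(trimethylsilyl)but-3-yn-1-yl]pyrrolidin-2-one | OC[C@@]1(CCC2(OCCO2)C(C)C)C(=O)NC[C@H]1CCC#C[Si](C)(C)C | intermediate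
14 | (3S,4S)-3-({[tert-butyl(diphenyl)silyl]oxy}methyl)-3-{2-[2-(propan-2-yl)-1,3-dioxolan-2-yl]ethyl}-4-[4-(trimethylsilyl)but-3-yn-1-yl]pyrrolidin-2-one | CC(C)(C)[Si](c1ccccc1)(c1ccccc1)OC[C@@]1(CCC2(OCCO2)C(C)C)C(=O)NC[C@H]1CCC#C[Si](C)(C)C | intermediate
15 | tert-butyl (3S,4S)-3-({[tert-butyl(diphenyl)silyl]oxy}methyl)-2-oxo-3-{2-[2-(propan-2-yl)-1,3-dioxolan-2-yl]ethyl}-4-[4-(trimethylsilyl)but-3-yn-1-yl]pyrrolidine-1-carboxylate | CC(C)(C)[Si](c1ccccc1)(c1ccccc1)OC[C@@]1(CCC2(OCCO2)C(C)C)C(=O)N(C(=O)OC(C)(C)C)C[C@H]1CCC#C[Si](C)(C)C | intermediate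
16 | tert-butyl N-[(2S,3S)-3-acetyl-3-({[tert-butyl(diphenyl)silyl]oxy}methyl)-5-[2-(propan-2-yl)-1,3-dioxolan-2-yl]-2-[4-(trimethylsilyl)but-3-yn-1-yl]pentyl]carbamate | CC(=O)[C@@](CO[Si](c1ccccc1)(c1ccccc1)C(C)(C)C)(CCC1(OCCO1)C(C)C)[C@@H](CNC(=O)OC(C)(C)C)CCC#C[Si](C)(C)C | intermediate
17 | (E)-2,4,6-tri(propan-2-yl)benzenesulfonylhydrazone of 16 (sulfonamide nitrogen syn to the methyl group) | C/C(=N\NS(=O)(=O)c1c(C(C)C)cc(C(C)C)cc1C(C)C)[C@@](CO[Si](c1ccccc1)(c1ccccc1)C(C)(C)C)(CCC1(OCCO1)C(C)C)[C@@H](CNC(=O)OC(C)(C)C)CCC#C[Si](C)(C)C | intermediate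
18 | methyl 3-oxocyclobutane-1-carboxylate | COC(=O)C1CC(=O)C1 | starting material
19 | 2-lithioalkene from 17: lithium on C15, carbamate as its N-lithio salt (not isolated) | [Li]C(=C)[C@@](CO[Si](c1ccccc1)(c1ccccc1)C(C)(C)C)(CCC1(OCCO1)C(C)C)[C@@H](CN([Li])C(=O)OC(C)(C)C)CCC#C[Si](C)(C)C | intermediate
20 | methyl cis-3-hydroxy-3-(alk-1-en-2-yl)cyclobutane-1-carboxylate: hydroxyl cis to the ester; the alkenyl carbon C15 carries quaternary C8 (CH2OTBDPS, ketal-ethyl chain and the C20 branch with CH2NHBoc and the 4-(trimethylsilyl)but-3-ynyl arm; C8 and C20 as in 16) | CC(C)C1(OCCO1)CC[C@@](CO[Si](c2ccccc2)(c2ccccc2)C(C)(C)C)([C@@H](CNC(=O)OC(C)(C)C)CCC#C[Si](C)(C)C)C(=C)[C@@]1(O)C[C@H](C(=O)OC)C1 | intermediate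
21 | N-methyl carbamate of 20 (CH2N(Me)Boc) | CC(C)C1(OCCO1)CC[C@@](CO[Si](c2ccccc2)(c2ccccc2)C(C)(C)C)([C@@H](CN(C)C(=O)OC(C)(C)C)CCC#C[Si](C)(C)C)C(=C)[C@@]1(O)C[C@H](C(=O)OC)C1 | intermediate
22 | 1-alkenylcyclobutanol with terminal alkyne (21 without the C-silyl group; hydroxyl cis to the ester) | CC(C)C1(OCCO1)CC[C@@](CO[Si](c2ccccc2)(c2ccccc2)C(C)(C)C)([C@@H](CN(C)C(=O)OC(C)(C)C)CCC#C)C(=C)[C@@]1(O)C[C@H](C(=O)OC)C1 | intermediate
23 | methyl 3-(bromomethyl)-4-oxocyclopentane-1-carboxylate with the C8 carbon on the bromomethyl-bearing quaternary C15; ester cis to C8; C13 and C15 as in the target | CC(C)C1(OCCO1)CC[C@@](CO[Si](c2ccccc2)(c2ccccc2)C(C)(C)C)([C@@H](CN(C)C(=O)OC(C)(C)C)CCC#C)[C@@]1(CBr)C[C@@H](C(=O)OC)CC1=O | intermediate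
24 | 23 with the alkyne converted into a 1-(triethylsilyl)vinyl group (silicon on C23) | CC(C)C1(OCCO1)CC[C@@](CO[Si](c2ccccc2)(c2ccccc2)C(C)(C)C)([C@@H](CN(C)C(=O)OC(C)(C)C)CCC(=C)[Si](CC)(CC)CC)[C@@]1(CBr)C[C@@H](C(=O)OC)CC1=O | intermediate
25 | 23 with the alkyne converted into a 1-iodovinyl group (iodine on C23) | CC(C)C1(OCCO1)CC[C@@](CO[Si](c2ccccc2)(c2ccccc2)C(C)(C)C)([C@@H](CN(C)C(=O)OC(C)(C)C)CCC(I)=C)[C@@]1(CBr)C[C@@H](C(=O)OC)CC1=O | intermediate
26 | secondary N-methylamine from 25 as its trifluoroacetate (not isolated) | CC(C)C1(OCCO1)CC[C@@](CO[Si](c2ccccc2)(c2ccccc2)C(C)(C)C)([C@@H](CNC)CCC(I)=C)[C@@]1(CBr)C[C@@H](C(=O)OC)CC1=O.OC(=O)C(F)(F)F | intermediate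
27 | spiro compound of N-methylpiperidine (N17, C16, C15, C8, C20, C19) and the cyclopentanone at C15; C13 ester cis to C8; C20 carries the 3-iodobut-3-enyl arm | CC(C)C1(OCCO1)CC[C@@]2(CO[Si](c3ccccc3)(c3ccccc3)C(C)(C)C)[C@H](CCC(I)=C)CN(C)C[C@@]24C[C@@H](C(=O)OC)CC4=O | intermediate
28 | lithium enolate of 27 (C26=C27; not isolated) | CC(C)C1(OCCO1)CC[C@@]2(CO[Si](c3ccccc3)(c3ccccc3)C(C)(C)C)[C@H](CCC(I)=C)CN(C)C[C@@]24C[C@@H](C(=O)OC)C=C4O[Li] | intermediate
29 | 27 with an allyl group on C26 trans to the C13 ester (C26 epimer of the target configuration) | CC(C)C1(OCCO1)CC[C@@]2(CO[Si](c3ccccc3)(c3ccccc3)C(C)(C)C)[C@H](CCC(I)=C)CN(C)C[C@@]24C[C@@H](C(=O)OC)[C@H](CC=C)C4=O | intermediate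
30 | potassium enolate of 29 (tetrasubstituted C26=C27; not isolated) | CC(C)C1(OCCO1)CC[C@@]2(CO[Si](c3ccccc3)(c3ccccc3)C(C)(C)C)[C@H](CCC(I)=C)CN(C)C[C@@]24C[C@@H](C(=O)OC)C(CC=C)=C4O[K] | intermediate
31 | 27 with an allyl group on C26 cis to the C13 ester (C26 as in the target) | CC(C)C1(OCCO1)CC[C@@]2(CO[Si](c3ccccc3)(c3ccccc3)C(C)(C)C)[C@H](CCC(I)=C)CN(C)C[C@@]24C[C@@H](C(=O)OC)[C@@H](CC=C)C4=O | intermediate
32 | tricyclic tertiary alcohol: cycloheptane closed by the C23–C27 bond, exocyclic methylene on C23, hydroxyl on C27 trans to C8, allyl on C26 | CC(C)C1(OCCO1)CC[C@@]2(CO[Si](c5ccccc5)(c5ccccc5)C(C)(C)C)[C@@H]3CCC(=C)[C@]4(O)[C@H](CC=C)[C@H](C(=O)OC)C[C@]24CN(C)C3 | intermediate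
33 | tetracyclic cyclopentene (C23=C24) with C9 OTBDPS, C13 methyl ester and dioxolane | CC(C)C1(OCCO1)CC[C@@]2(CO[Si](c7ccccc7)(c7ccccc7)C(C)(C)C)[C@@H]3CCC4=CC[C@H]5[C@]4(O)[C@@]2(C[C@H]5C(=O)OC)CN(C)C3 | intermediate
34 | hydroxy ester from 33 (free C9 hydroxyl; not isolated) | CC(C)C1(OCCO1)CC[C@@]2(CO)[C@@H]3CCC4=CC[C@H]5[C@]4(O)[C@@]2(C[C@H]5C(=O)OC)CN(C)C3 | intermediate
35 | ethylene ketal of the target at C4 | CC(C)C1(OCCO1)CC[C@]12COC(=O)[C@@H]3C[C@]14CN(C)C[C@H]2CCC1=CC[C@H]3[C@@]14O | intermediate
36 | CNP0242289.1 | CC(C)C(=O)CC[C@]12COC(=O)[C@@H]3C[C@]14CN(C)C[C@H]2CCC1=CC[C@H]3[C@@]14O | target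

**Totals**

Total step count: 24. Longest linear sequence: 24 steps (1 to 36); compounds 3, 6, 10 and 18 enter as purchased materials.

**Steps most likely to fail**

1. Step 15. Bromine may be delivered to the wrong olefin face, so that the other ring CH2 migrates and C15 and C13 come out inverted relative to C8; the terminal alkyne C–H may also be brominated. Fallback: setting out from 22, hydroxyl-directed epoxidation (VO(acac)2, t-BuOOH, CH2Cl2, 0 °C; a chiral hydroxamic acid ligand on vanadium can add reagent control) would give the epoxy cyclobutanol F1, in which oxygen is delivered from the metal bound to the carbinol. Yb(OTf)3 in CH2Cl2 would then trigger the epoxide-opening semipinacol shift to the 2-(hydroxymethyl)cyclopentanone F2. Tf2O and 2,6-lutidine convert it into the neopentyl triflate F3, and Bu4NBr in acetone displaces the triflate, which comes back to the route at 23.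

2. Step 20. Protonation of the tetrasubstituted enolate may show poor facial selectivity, or the cis ketone may revert to the trans isomer by enolisation before the ring closure of step 21. Fallback: setting out from 29, enolate bromination (KN(SiMe3)2, then NBS, −78 °C) would give the α-bromo ketone F4, and DBU eliminates HBr towards the acidic C13–H to give the 2-allyl enone F5, in which C26 is no longer a stereocentre. The same CrCl2/NiCl2 ring closure then gives the dienyl carbinol F6, and ring-closing metathesis gives the bicyclic diene ester F7. Conjugate reduction of the unsaturated ester (Mg, MeOH) can place hydrogen on C26 only on the face that keeps the two five-membered rings cis-fused, and comes back to the route at 33; a wrong C13 epimer would be drained by the DBU lactonisation of step 23.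

3. Step 21. The alkenylchromium intermediate may be protonated or dimerise faster than it adds to the hindered, doubly α-branched ketone. Fallback: setting out from 31, the non-basic chromium coupling is replaced by an anionic ring closure: iodine–lithium exchange with t-BuLi (2.1 equiv) in THF/Et2O/pentane at −100 °C would give the alkenyllithium F8, which closes the seven-membered ring onto C27 faster than it attacks the ester, and comes back to the route at 32 after aqueous quench at low temperature.

**Further compounds**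

F1 | step 15 | epoxy cyclobutanol (C15–C16 epoxide of 22, oxygen anti to the migrating CH2) | CC(C)C1(OCCO1)CC[C@@](CO[Si](c2ccccc2)(c2ccccc2)C(C)(C)C)([C@@H](CN(C)C(=O)OC(C)(C)C)CCC#C)[C@@]2(CO2)[C@@]1(O)C[C@H](C(=O)OC)C1
F2 | step 15 | 2-(hydroxymethyl)cyclopentanone (23 with OH in place of Br) | CC(C)C1(OCCO1)CC[C@@](CO[Si](c2ccccc2)(c2ccccc2)C(C)(C)C)([C@@H](CN(C)C(=O)OC(C)(C)C)CCC#C)[C@@]1(CO)C[C@@H](C(=O)OC)CC1=O
F3 | step 15 | neopentyl triflate of F2 | CC(C)C1(OCCO1)CC[C@@](CO[Si](c2ccccc2)(c2ccccc2)C(C)(C)C)([C@@H](CN(C)C(=O)OC(C)(C)C)CCC#C)[C@@]1(COS(=O)(=O)C(F)(F)F)C[C@@H](C(=O)OC)CC1=O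
F4 | step 20 | α-bromo ketone (29 brominated at C26, bromine anti to the C13 ester) | CC(C)C1(OCCO1)CC[C@@]2(CO[Si](c3ccccc3)(c3ccccc3)C(C)(C)C)[C@H](CCC(I)=C)CN(C)C[C@@]24C[C@@H](C(=O)OC)[C@@](Br)(CC=C)C4=O
F5 | step 20 | 2-allyl enone (C13=C26, conjugated with ketone and ester) | CC(C)C1(OCCO1)CC[C@@]2(CO[Si](c3ccccc3)(c3ccccc3)C(C)(C)C)[C@H](CCC(I)=C)CN(C)C[C@@]24CC(C(=O)OC)=C(CC=C)C4=O
F6 | step 20 | dienyl carbinol (seven-membered ring closed at C23–C27, C13=C26 retained) | CC(C)C1(OCCO1)CC[C@@]2(CO[Si](c5ccccc5)(c5ccccc5)C(C)(C)C)[C@@H]3CCC(=C)[C@]4(O)C(CC=C)=C(C(=O)OC)C[C@]24CN(C)C3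
F7 | step 20 | bicyclic diene ester (C23=C24 and C13=C26) | CC(C)C1(OCCO1)CC[C@@]2(CO[Si](c7ccccc7)(c7ccccc7)C(C)(C)C)[C@@H]3CCC4=CCC5=C(C(=O)OC)C[C@@]2(CN(C)C3)[C@]45O
F8 | step 21 | alkenyllithium (31 with lithium in place of iodine on C23) | CC(C)C1(OCCO1)CC[C@@]2(CO[Si](c3ccccc3)(c3ccccc3)C(C)(C)C)[C@H](CCC([Li])=C)CN(C)C[C@@]24C[C@@H](C(=O)OC)[C@@H](CC=C)C4=O
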